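Readings and results are simulated for substances that don't exist, noise included.

The ratio of Q to L in the winter run read 19.2 at 120 min, but L is known there to within 1 percentage point, so that ratio is loose. The rate of Q formation says more.

in all of them: J 0.40 M
- winter: G 0.04 mol%; run made earlier
- flask: G 0.08 mol%; time 10 h

winter run (percent of the J charged)

| time / min | Q / % | L / % |
|---|---|---|
| 10.0 | 2.0 | 0.8 |
| 20.0 | 8.6 | 1.3 |
| 30.0 | 13.3 | 1.5 |
| 60.0 | 27.3 | 2.5 |
| 120 | 46.2 | 2.4 |

(scatter of a reading: 1 percentage point)

- ratio of Q to L at 6.0 min
- ratio of Q to L at 10 h
- which of Q and L there is more of at 10 h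

- as a solid, counted per litre of solution: J
- at the start none of J is in solution
- no earlier run changes the charge of G; that part of a forecast is a guess

Between 20.0 min and 60.0 min, the winter run made Q at 0.281 /h, as a fraction of the charge. Between 60.0 min and 120 min, the rate was 0.189 /h, a factor of 0.674. The charge not yet turned into Q accounts for a factor of 0.771, which leaves a further 0.874 of slowing unexplained, a hint that the rate is heading for zero short of full conversion.

Read as steady decay, the rate halves every 1.46 h. The halving count, the time of a flask divided by this halving time, is 6.84 for the new flask, taking no credit for its doubled G. That leaves 0.873% of the rate at 10 h. Summing the same decay beyond 120 min carries Q to about 77.7% of the charge by 10 h, still with no credit for G. This reckoning covers the rate of Q and gives no figure for L, so it commits to no ratio.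

The forecast gave 3 (1 to 7) at 6.0 min and 32 (15 to 60) at 10 h, with Q ahead, on the ground that the loss of charge “would consume essentially all J by 10 h”.

The flask gave ratios of 13.8 and 14.1, with Q ahead at 54.9% against 3.89% of L.

    J ⇌ D, rate k1*(cs1 - [D]) while solid is left; crystals form when [D] > cs1 (solubility = 0.260 M, k = 2.83 × 10⁻⁴ /s)
    Q + G ⇌ L + G, rate k2*[G]*[Q] forward; the back reaction follows from the equilibrium constant (K = 0.0710, k = 0.511 /M/s)
    D + G ⇌ Q + G, rate k3*[D]*[G] forward; the back reaction follows from the equilibrium constant (K = 1.33, k = 12.5 /M/s)
    L ⇌ D (k = 0.00311 /s)

In the flask, the half-life of Q by forward loss to L, 1.2 h, is short against 10 h, and the backward turnover of that step is 100% of the forward one, the mark of thermodynamic control. By the count of 6.84 Q in the flask had stopped moving, standing at 54.9% at 5.00 h and 54.9% at 10.0 h, less than the 77.7% reckoned.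

The neighbour with 0.02 mol% of G has half the winter loading. If the halving time stretches in proportion, its count is 3.42, leaving 9.36% of the rate. That neighbour gave a ratio of 14.1 at 10 h, with Q at 54.9%.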